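**Plan**
- Locants: unprimed for the 5,7-dihydroxy chroman-2-one (unit A), primed for the 5′,6′,7′,8′-tetrahydroxy chroman-2-one (unit B); the target is (3R,4S,3′S,4′R), with H3/H4 cis and H3′/H4′ cis.
- Enabling feature: in ring B, O1′ sits on C8a′ para to the C6′ hydroxyl, so unit B is a hydroquinone monoester. Its ortho-quinone methide (C8a′=O, C4a′=C4′) is therefore the tautomer of a fully substituted 2-benzyl-1,4-benzoquinone.
- Retrosynthesis: first the seven O–CH3 bonds (6′-OH stays free), then C3′–C4′ together with O1′–C2′, then C3–C4 together with O1–C2, last the aryl–CH2 and aryl–CH(OH) bonds.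
- Forward: the benzylquinone is made from 1,2,4,5-tetramethoxybenzene in four steps. The lactone ring of unit A closes first, by a carbene-catalysed annulation that leaves a 4-nitrophenyl acetate arm on C3. The lactone ring of unit B closes when that arm meets the quinone tautomer, and BBr3 finishes.
- Stereochemistry: C3/C4 come from a chiral triazolylidene (endo, cis); C3′/C4′ come from its enantiomer in the key step (endo, cis).

Key step: step 9

Remark on descriptors: the unit-A ester is (3S,4S) and becomes 3R in the dimer without any change in space, because the CH2 arm ranks below C4 whereas C3′ ranks above it.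
Assumption: the sense of induction of the two enantiomeric triazolium precatalysts is assigned from the usual endo model of azolium-enolate [4+2] annulations; if the model is reversed, the two precatalysts change places between steps 8 and 9.

**Step 1**
Reactants: 1 1,2,4,5-tetramethoxybenzene
Product: 4 2,3,5,6-tetramethoxyphenol, via 2,3,5,6-tetramethoxyphenyllithium 2 (not isolated), via lithium trimethoxy(2,3,5,6-tetramethoxyphenyl)borate 3 (not isolated)
Conditions: n-BuLi, TMEDA, THF, 0 °C; B(OMe)3, −78 °C → rt; AcOH, H2O2 (30 % aq.), 0 °C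
Reagents that add atoms: hydrogen peroxide, OO
Why: Directed ortho-lithiation at one of the two equivalent ring hydrogens, each flanked by two methoxy groups, then borylation and peroxide oxidation (1,2-aryl shift from boron to oxygen) should turn C–H into C–OH.

**Step 2**
Reactants: 4 2,3,5,6-tetramethoxyphenol
Product: 5 pentamethoxybenzene
Conditions: MeI, K2CO3, acetone, reflux
Reagents that add atoms: iodomethane, CI
Why: Williamson O-methylation of the phenoxide, which is the only nucleophilic site.

**Step 3**
Reactants: 5 pentamethoxybenzene; 6 4-methoxybenzyl alcohol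
Product: 7 1,2,3,4,5-pentamethoxy-6-(4-methoxybenzyl)benzene
Conditions: Sc(OTf)3 (5 mol %), MeNO2, 50 °C
Reagents that add atoms: none
Why: Friedel–Crafts benzylation in which the Lewis acid ionises the alcohol to the 4-methoxybenzyl cation, which can only attack the single unsubstituted position of the electron-rich arene.

**Step 4**
Reactants: 7 1,2,3,4,5-pentamethoxy-6-(4-methoxybenzyl)benzene
Product: 8 2,3,5-trimethoxy-6-(4-methoxybenzyl)-1,4-benzoquinone
Conditions: (NH4)2Ce(NO3)6 (2.5 equiv), MeCN–H2O (2:1), 0 °C
Reagents that add atoms: water, O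
Why: Oxidative demethylation of a para-dimethoxyarene at the most easily oxidised ring; the two para pairs of methoxy groups that can become carbonyls are related by symmetry and give the same quinone, and the pair through the benzyl-bearing carbon cannot react.

**Step 5**
Reactants: 9 2-hydroxy-4,6-dimethoxybenzaldehyde; 10 4-methoxyphenylmagnesium bromide
Product: 11 racemic 2-[hydroxy(4-methoxyphenyl)methyl]-3,5-dimethoxyphenol
Conditions: 10 (2.5 equiv), THF, 0 °C → rt; sat. aq. NH4Cl
Reagents that add atoms: none
Why: Grignard addition in which the first equivalent deprotonates the phenol and a further equivalent adds to the aldehyde; the racemic carbinol centre is erased in step 8.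

**Step 6**
Reactants: 11 racemic 2-[hydroxy(4-methoxyphenyl)methyl]-3,5-dimethoxyphenol
Product: 12 racemic 3,5-dimethoxy-2-[(4-methoxyphenyl)(4-methylbenzenesulfonyl)methyl]phenol
Conditions: TolSO2Na (2 equiv), HCO2H–H2O (1:1), rt
Reagents that add atoms: sodium 4-methylbenzenesulfinate, Cc1ccc(cc1)S(=O)[O-].[Na+]
Why: Acid-promoted ionisation of the electron-rich ortho-hydroxybenzhydrol and capture of the cation at sulfinate sulfur (SN1-type substitution) should give a storable sulfone that releases the ortho-quinone methide under base; the centre stays racemic.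

**Step 7**
Reactants: 13 succinyl chloride; 14 4-nitrophenol
Product: 15 bis(4-nitrophenyl) succinate
Conditions: 14 (2.1 equiv in all), Et3N (2.2 equiv), CH2Cl2, 0 °C → rt
Reagents that add atoms: 4-nitrophenol (the second equivalent of 14, for the other acid chloride end), Oc1ccc(cc1)[N+](=O)[O-]
Why: Twofold O-acylation of the phenol by the diacid chloride (Schotten–Baumann-type esterification), one molecule of 14 being taken up at each acyl chloride end with the amine binding both equivalents of HCl.

**Step 8**
Reactants: 12 racemic 3,5-dimethoxy-2-[(4-methoxyphenyl)(4-methylbenzenesulfonyl)methyl]phenol; 15 bis(4-nitrophenyl) succinate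
Product: 17 4-nitrophenyl 2-[(3S,4S)-5,7-dimethoxy-4-(4-methoxyphenyl)-2-oxochroman-3-yl]acetate, via (6E)-3,5-dimethoxy-6-(4-methoxybenzylidene)cyclohexa-2,4-dien-1-one 16 (not isolated)
Conditions: 15 (3 equiv), (5aR,10bS)-2-(2,4,6-trimethylphenyl)-5a,10b-dihydro-4H,6H-indeno[2,1-b][1,2,4]triazolo[4,3-d][1,4]oxazinium chloride (15 mol %), K2CO3 (2.5 equiv), 4 Å MS, THF, 0 °C → rt
Reagents that add atoms: none
Why: Carbene-catalysed [4+2] annulation of an ester-derived azolium enolate with an ortho-quinone methide: the carbene displaces 4-nitrophenoxide from one end of 15, the acyl azolium is deprotonated to the Z-enolate, this adds endo to 16 (released from 12 by base-induced loss of sulfinate) and the phenoxide lactonises with release of the carbene; the catalyst face sets C3 and endo approach to the E-methide sets C4 cis to it, while the excess of 15 holds back a second annulation.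

**Step 9**
Reactants: 8 2,3,5-trimethoxy-6-(4-methoxybenzyl)-1,4-benzoquinone; 17 4-nitrophenyl 2-[(3S,4S)-5,7-dimethoxy-4-(4-methoxyphenyl)-2-oxochroman-3-yl]acetate
Product: 19 (3R,4S,3'S,4'R)-6'-hydroxy-5,5',7,7',8'-pentamethoxy-4,4'-bis(4-methoxyphenyl)-[3,3'-bichromane]-2,2'-dione, via (6E)-4-hydroxy-2,3,5-trimethoxy-6-(4-methoxybenzylidene)cyclohexa-2,4-dien-1-one 18 (not isolated)
Conditions: 8 (1.5 equiv), (5aS,10bR)-2-(2,4,6-trimethylphenyl)-5a,10b-dihydro-4H,6H-indeno[2,1-b][1,2,4]triazolo[4,3-d][1,4]oxazinium chloride (20 mol %), iPr2NEt (1.5 equiv), 4 Å MS, THF, rt, Ar, dark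
Reagents that add atoms: none
Why: Proposed new method: iPr2NEt and the 4-nitrophenoxide set free act as a proton shuttle that moves one benzylic hydrogen of quinone 8 (acidified through the C6=C5–C4=O vinylogous path and by the anisyl ring) onto the C4 oxygen, giving the 6′-hydroxy ortho-quinone methide 18, while the triazolylidene displaces 4-nitrophenoxide from 17 and the acyl azolium is deprotonated at its CH2 to the Z-azolium enolate. The enolate carbon adds to the methide carbon of 18 (bond C3′–C4′) and the C8a′ oxygen then acylates at the azolium carbonyl (bond O1′–C2′), which frees the carbene; the closest known chemistry is the base-induced tautomerisation of 2-alkyl-1,4-benzoquinones to ortho-quinone methides with [4+2] trapping on one side and the carbene-catalysed [4+2] annulation of ester-derived azolium enolates with sulfone-derived ortho-quinone methides (as in step 8) on the other, and merging them in one flask is what is new. The only ring formed, the lactone ring of unit B, closes as an asynchronous hetero-Diels–Alder addition whose second event is a 6-exo-trig O-acylation. C3′ is set by the catalyst, whose indane wall blocks one enolate face (the enantiomer of the step 8 catalyst is used because unit B has the opposite sense to unit A), and C4′ is set relative to C3′ by endo approach to the E-methide, which places H3′ and H4′ cis. The step needs acyl transfer at the 4-nitrophenyl ester and not at the aryl lactone of 17 (far better leaving group, unhindered carbonyl), enolisation at the side-chain CH2 and not at C3 (only the CH2 is alpha to the azolium carbonyl), and attack at the methide carbon only: the quinone ring bears no hydrogen, so ring conjugate addition has no site, and the 6′-oxygen is flanked by two methoxy groups and is a poor acyl acceptor. The resident C3 centre next to the enolate carbon may reinforce or oppose the catalyst, so reagent control is relied on.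

**Step 10**
Reactants: 19 (3R,4S,3'S,4'R)-6'-hydroxy-5,5',7,7',8'-pentamethoxy-4,4'-bis(4-methoxyphenyl)-[3,3'-bichromane]-2,2'-dione
Product: 20 (3R,4S,3'S,4'R)-5,5',6',7,7',8'-hexahydroxy-4,4'-bis(4-hydroxyphenyl)-[3,3'-bichromane]-2,2'-dione
Conditions: BBr3 (20 equiv), CH2Cl2, −78 °C → rt; degassed H2O, 0 °C, Ar
Reagents that add atoms: none
Why: Lewis-acid cleavage of the seven aryl methyl ethers (bromide attacks the methyl group of each borane-complexed ether); the aryl lactones are inert to BBr3, no base is present that could epimerise C3 or C3′, and work-up under argon protects the tetrahydroxyaryl ring from air.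

**Compound list**
1 | 1,2,4,5-tetramethoxybenzene | COc1cc(OC)c(OC)cc1OC | starting material
2 | 2,3,5,6-tetramethoxyphenyllithium (formed in the flask) | [Li]c1c(OC)c(OC)cc(OC)c1OC | intermediate
3 | lithium trimethoxy(2,3,5,6-tetramethoxyphenyl)borate (formed in the flask) | [Li+].CO[B-](OC)(OC)c1c(OC)c(OC)cc(OC)c1OC | intermediate
4 | 2,3,5,6-tetramethoxyphenol | COc1cc(OC)c(OC)c(O)c1OC | intermediate
5 | pentamethoxybenzene | COc1cc(OC)c(OC)c(OC)c1OC | intermediate
6 | 4-methoxybenzyl alcohol | COc1ccc(CO)cc1 | starting material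
7 | 1,2,3,4,5-pentamethoxy-6-(4-methoxybenzyl)benzene | COc1ccc(Cc2c(OC)c(OC)c(OC)c(OC)c2OC)cc1 | intermediate
8 | 2,3,5-trimethoxy-6-(4-methoxybenzyl)-1,4-benzoquinone | COC1=C(OC)C(=O)C(Cc2ccc(OC)cc2)=C(OC)C1=O | intermediate
9 | 2-hydroxy-4,6-dimethoxybenzaldehyde | COc1cc(O)c(C=O)c(OC)c1 | starting material
10 | 4-methoxyphenylmagnesium bromide (THF solution) | COc1ccc([Mg]Br)cc1 | starting material
11 | racemic 2-[hydroxy(4-methoxyphenyl)methyl]-3,5-dimethoxyphenol | COc1ccc(cc1)C(O)c1c(O)cc(OC)cc1OC | intermediate
12 | racemic 3,5-dimethoxy-2-[(4-methoxyphenyl)(4-methylbenzenesulfonyl)methyl]phenol | COc1ccc(cc1)C(c1c(O)cc(OC)cc1OC)S(=O)(=O)c1ccc(C)cc1 | intermediate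
13 | succinyl chloride | O=C(Cl)CCC(=O)Cl | starting material
14 | 4-nitrophenol | Oc1ccc(cc1)[N+](=O)[O-] | starting material
15 | bis(4-nitrophenyl) succinate | O=C(CCC(=O)Oc1ccc(cc1)[N+](=O)[O-])Oc1ccc(cc1)[N+](=O)[O-] | intermediate
16 | (6E)-3,5-dimethoxy-6-(4-methoxybenzylidene)cyclohexa-2,4-dien-1-one (formed in the flask) | COc1ccc(cc1)/C=C1/C(=O)C=C(OC)C=C1OC | intermediate
17 | 4-nitrophenyl 2-[(3S,4S)-5,7-dimethoxy-4-(4-methoxyphenyl)-2-oxochroman-3-yl]acetate | O=C(C[C@@H]1C(=O)Oc2cc(OC)cc(OC)c2[C@@H]1c1ccc(OC)cc1)Oc1ccc(cc1)[N+](=O)[O-] | intermediate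
18 | (6E)-4-hydroxy-2,3,5-trimethoxy-6-(4-methoxybenzylidene)cyclohexa-2,4-dien-1-one (formed in the flask) | O=C1C(OC)=C(OC)C(O)=C(OC)/C1=C\c1ccc(OC)cc1 | intermediate
19 | (3R,4S,3'S,4'R)-6'-hydroxy-5,5',7,7',8'-pentamethoxy-4,4'-bis(4-methoxyphenyl)-[3,3'-bichromane]-2,2'-dione | O=C1Oc2cc(OC)cc(OC)c2[C@H](c2ccc(OC)cc2)[C@@H]1[C@H]1C(=O)Oc2c(OC)c(OC)c(O)c(OC)c2[C@H]1c1ccc(OC)cc1 | intermediate
20 | (3R,4S,3'S,4'R)-5,5',6',7,7',8'-hexahydroxy-4,4'-bis(4-hydroxyphenyl)-[3,3'-bichromane]-2,2'-dione | O=C1Oc2cc(O)cc(O)c2[C@H](c2ccc(O)cc2)[C@@H]1[C@H]1C(=O)Oc2c(O)c(O)c(O)c(O)c2[C@H]1c1ccc(O)cc1 | target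

**Step count**
Total: 10 steps. Longest linear sequence: 6 steps (1, 2, 3, 4, 9, 10).

**Steps most likely to fail**

Step 9. The tautomer equilibrium may supply the ortho-quinone methide too slowly, so that the carbene or the acyl azolium is used up by the quinone (electron transfer, O-acylation) or the methide condenses with itself. Double stereodifferentiation with the resident C3 centre may also erode the facial selectivity. The fallback makes the heterodiene by sulfinate elimination at the phenol oxidation level, using only known reaction types; it sets out from 5 (and uses 17) and comes back at 20. Friedel–Crafts acylation of 5 with 4-methoxybenzoyl chloride (AlCl3, CH2Cl2) should give (4-methoxyphenyl)(pentamethoxyphenyl)methanone F1. BCl3 then removes one of the two equivalent ortho methyl groups through the ketone chelate to give (2-hydroxy-3,4,5,6-tetramethoxyphenyl)(4-methoxyphenyl)methanone F2. NaBH4 reduction gives racemic 2-[hydroxy(4-methoxyphenyl)methyl]-3,4,5,6-tetramethoxyphenol F3, and sodium 4-methylbenzenesulfinate in aqueous formic acid converts it into racemic 2,3,4,5-tetramethoxy-6-[(4-methoxyphenyl)(4-methylbenzenesulfonyl)methyl]phenol F4. Under the conditions of step 8, with the catalyst enantiomer of step 9, F4 loses sulfinate to (6E)-2,3,4,5-tetramethoxy-6-(4-methoxybenzylidene)cyclohexa-2,4-dien-1-one F5, formed in the flask. This is annulated with the azolium enolate of 17 to (3R,4S,3'S,4'R)-5,5',6',7,7',8'-hexamethoxy-4,4'-bis(4-methoxyphenyl)-[3,3'-bichromane]-2,2'-dione F6, and BBr3 as in step 10 leads to 20.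

Step 8. The first annulation product still carries an activated ester and may enter the catalytic cycle a second time. Enolisation of the unactivated succinate may also be slow enough for ortho-quinone methide oligomerisation and base-induced cis-to-trans epimerisation at C3 to compete. The fallback masks the second carboxyl; it sets out from 12 (with 14) and comes back at 17. Mono-tert-butyl succinate and 14 (DCC, catalytic DMAP) give tert-butyl 4-nitrophenyl succinate F7. The carbene annulation with 12 under the step 8 conditions, now with a single activated ester, gives tert-butyl 2-[(3S,4S)-5,7-dimethoxy-4-(4-methoxyphenyl)-2-oxochroman-3-yl]acetate F8. TFA in CH2Cl2 frees 2-[(3S,4S)-5,7-dimethoxy-4-(4-methoxyphenyl)-2-oxochroman-3-yl]acetic acid F9, and DCC with 14 gives 17.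

Step 10. Ether cleavage may stop short at the crowded ring-B positions, and the freed tetrahydroxyaryl ring may be oxidised by air during isolation. The fallback isolates a protected form; it sets out from 19 and comes back at 20. After the BBr3 treatment the mixture is quenched with methanol and evaporated, and the crude polyphenol is acetylated without isolation (Ac2O, pyridine) to (3R,4S,3'S,4'R)-4,4'-bis(4-acetoxyphenyl)-2,2'-dioxo-[3,3'-bichromane]-5,5',6',7,7',8'-hexayl hexaacetate F10, which can be purified on silica. Acid methanolysis (HCl in MeOH, 0 °C → rt) then removes the acetates without base; evaporation from toluene recloses any lactone that opened, giving 20.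

**Further compounds**
F1 | step 9 | (4-methoxyphenyl)(pentamethoxyphenyl)methanone | COc1ccc(cc1)C(=O)c1c(OC)c(OC)c(OC)c(OC)c1OC
F2 | step 9 | (2-hydroxy-3,4,5,6-tetramethoxyphenyl)(4-methoxyphenyl)methanone | COc1ccc(cc1)C(=O)c1c(O)c(OC)c(OC)c(OC)c1OC
F3 | step 9 | racemic 2-[hydroxy(4-methoxyphenyl)methyl]-3,4,5,6-tetramethoxyphenol | COc1ccc(cc1)C(O)c1c(O)c(OC)c(OC)c(OC)c1OC
F4 | step 9 | racemic 2,3,4,5-tetramethoxy-6-[(4-methoxyphenyl)(4-methylbenzenesulfonyl)methyl]phenol | COc1ccc(cc1)C(c1c(O)c(OC)c(OC)c(OC)c1OC)S(=O)(=O)c1ccc(C)cc1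
F5 | step 9 | (6E)-2,3,4,5-tetramethoxy-6-(4-methoxybenzylidene)cyclohexa-2,4-dien-1-one | O=C1C(OC)=C(OC)C(OC)=C(OC)/C1=C\c1ccc(OC)cc1
F6 | step 9 | (3R,4S,3'S,4'R)-5,5',6',7,7',8'-hexamethoxy-4,4'-bis(4-methoxyphenyl)-[3,3'-bichromane]-2,2'-dione | O=C1Oc2cc(OC)cc(OC)c2[C@H](c2ccc(OC)cc2)[C@@H]1[C@H]1C(=O)Oc2c(OC)c(OC)c(OC)c(OC)c2[C@H]1c1ccc(OC)cc1
F7 | step 8 | tert-butyl 4-nitrophenyl succinate | CC(C)(C)OC(=O)CCC(=O)Oc1ccc(cc1)[N+](=O)[O-]
F8 | step 8 | tert-butyl 2-[(3S,4S)-5,7-dimethoxy-4-(4-methoxyphenyl)-2-oxochroman-3-yl]acetate | CC(C)(C)OC(=O)C[C@@H]1C(=O)Oc2cc(OC)cc(OC)c2[C@@H]1c1ccc(OC)cc1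
F9 | step 8 | 2-[(3S,4S)-5,7-dimethoxy-4-(4-methoxyphenyl)-2-oxochroman-3-yl]acetic acid | OC(=O)C[C@@H]1C(=O)Oc2cc(OC)cc(OC)c2[C@@H]1c1ccc(OC)cc1
F10 | step 10 | (3R,4S,3'S,4'R)-4,4'-bis(4-acetoxyphenyl)-2,2'-dioxo-[3,3'-bichromane]-5,5',6',7,7',8'-hexayl hexaacetate | O=C1Oc2cc(OC(C)=O)cc(OC(C)=O)c2[C@H](c2ccc(OC(C)=O)cc2)[C@@H]1[C@H]1C(=O)Oc2c(OC(C)=O)c(OC(C)=O)c(OC(C)=O)c(OC(C)=O)c2[C@H]1c1ccc(OC(C)=O)cc1
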